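**Plan**

1. Retrosynthesis: the C6 angelate and the C12 ester oxidation level are taken off first, then ring B is cut at C7–C8. The enabling feature is the equatorial 8α-hydroxyl on C8 next to C7, which carries the C11(=C13) propenyl unit; this homoallylic alcohol in ring B is the product pattern of a carbonyl-ene reaction between a C8 aldehyde (on C9) and a C7=C11 isopropylidene alkene (on C6).
2. The 7,8-seco precursor is cut further at C6–C7 (alkenyl Grignard on a lactol), C5–C6 (carbonylation of a C5 enol triflate), C4–C15 (enolate methylation) and C10–C9 (enolate allylation).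
3. Forward: ring A is the ring of 2-methylcyclohex-2-enone. A temporary lactone ring (C5–C6–O–C8–C9–C10) is fused on to control C4 and C5 and is opened again. Ring B is closed last by the ene reaction, after which the angelate and the acrylate are installed.
4. Stereochemistry: CBS reduction and hydroxyl-directed epoxidation fix C1; allylation anti to O1 fixes C10; the angular C14 methyl steers epoxidation (C4) and protonation (C5); a magnesium chelate sets C6; the chair ene transition state sets C7 and C8; the Z geometry comes from angelic acid.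

Key step: step 16

Remark: the target is read as methyl 6α-angeloyloxy-1β,4α,8α-trihydroxyeudesm-11(13)-en-12-oate (5α-H, 7α-H, 10β-CH3); eudesmane numbering is kept for every intermediate, and β means the face of ring A that carries the C10 methyl (C14).

**Route**

Step 1
Reactants: 1 2-methylcyclohex-2-en-1-one
Product: 2 (S)-2-methylcyclohex-2-en-1-ol
Conditions: (R)-1-methyl-3,3-diphenyltetrahydro-1H,3H-pyrrolo[1,2-c][1,3,2]oxazaborole ((R)-Me-CBS, 10 mol %), BH3·SMe2, THF, −20 °C; aq. work-up
Reagents that add atoms: none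
Why: Corey–Bakshi–Shibata reduction, in which the borane–oxazaborolidine complex binds the ketone with the methyl-bearing alkene carbon as the large group and delivers hydride to one carbonyl face, should give the (S)-allylic alcohol, the source of absolute configuration for the whole route.

Step 2
Reactants: 2 (S)-2-methylcyclohex-2-en-1-ol
Product: 3 (1S,2S,6R)-1-methyl-7-oxabicyclo[4.1.0]heptan-2-ol (epoxide cis to OH)
Conditions: VO(acac)2 (2 mol %), tBuOOH, CH2Cl2, 0 °C → rt
Reagents that add atoms: tert-butyl hydroperoxide, CC(C)(C)OO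
Why: Hydroxyl-directed epoxidation, in which the vanadium-bound tert-butyl peroxide is delivered from the allylic alkoxide to the alkene face syn to the hydroxyl, sets the future C1 oxygen on the β face relative to the carbinol.

Step 3
Reactants: 3 (1S,2S,6R)-1-methyl-7-oxabicyclo[4.1.0]heptan-2-ol
Product: 4 (1R,6R)-1-methyl-7-oxabicyclo[4.1.0]heptan-2-one
Conditions: (nPr4N)[RuO4] (5 mol %), N-methylmorpholine N-oxide, 4 Å molecular sieves, CH2Cl2, rt
Reagents that add atoms: none
Why: Ley–Griffith oxidation of a secondary alcohol under neutral conditions should leave the epoxide untouched and removes the carbinol centre once it has done its directing work, so that C1 now carries the absolute configuration.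

Step 4
Reactants: 4 (1R,6R)-1-methyl-7-oxabicyclo[4.1.0]heptan-2-one; 5 allyl bromide
Product: 7 (2S,3R)-3-hydroxy-2-methyl-2-(prop-2-en-1-yl)cyclohexan-1-one, via dilithium enolate alkoxide 6 (not isolated)
Conditions: Li (2.1 equiv), NH3(l)/THF, −78 °C; then allyl bromide, −78 → −33 °C; NH4Cl
Reagents that add atoms: allyl bromide (compound 5), C=CCBr
Why: Reductive alkylation of an α,β-epoxy ketone, in which two-electron reduction breaks the C10–O bond to give the C5/C10 enolate regiospecifically and allyl bromide then attacks C10 anti to the neighbouring C1–OLi group (held pseudo-axial by allylic strain with the C10 methyl), should create the quaternary centre with allyl trans and methyl cis to the C1 oxygen.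

Step 5
Reactants: 7 (2S,3R)-3-hydroxy-2-methyl-2-(prop-2-en-1-yl)cyclohexan-1-one
Product: 8 (2S,3R)-3-[(tert-butyldimethylsilyl)oxy]-2-methyl-2-(prop-2-en-1-yl)cyclohexan-1-one
Conditions: TBSOTf, 2,6-lutidine, CH2Cl2, −78 → 0 °C
Reagents that add atoms: tert-butyldimethylsilyl triflate, CC(C)(C)[Si](C)(C)OS(=O)(=O)C(F)(F)F
Why: Silylation of a hindered secondary alcohol with a silyl triflate and a hindered pyridine base protects O1 as an ether that is stable to every step up to the final deprotection.

Step 6
Reactants: 8 (2S,3R)-3-[(tert-butyldimethylsilyl)oxy]-2-methyl-2-(prop-2-en-1-yl)cyclohexan-1-one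
Product: 9 (2S,3R)-3-[(tert-butyldimethylsilyl)oxy]-2,6-dimethyl-2-(prop-2-en-1-yl)cyclohexan-1-one (both epimers at ring C6, which is eudesmane C4)
Conditions: LiN(iPr)2, THF, −78 °C; MeI, −78 → −20 °C
Reagents that add atoms: iodomethane, CI
Why: Kinetic enolate alkylation can only take place at C4 because C10 is quaternary, and the new centre, formed as an epimeric mixture, becomes trigonal in the next step.

Step 7
Reactants: 9 (2S,3R)-3-[(tert-butyldimethylsilyl)oxy]-2,6-dimethyl-2-(prop-2-en-1-yl)cyclohexan-1-one
Product: 10 (5R,6S)-5-[(tert-butyldimethylsilyl)oxy]-2,6-dimethyl-6-(prop-2-en-1-yl)cyclohex-1-en-1-yl trifluoromethanesulfonate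
Conditions: KN(SiMe3)2, THF, −78 °C; PhNTf2, −78 → 0 °C
Reagents that add atoms: N-phenylbis(trifluoromethanesulfonimide), O=S(=O)(N(c1ccccc1)S(=O)(=O)C(F)(F)F)C(F)(F)F
Why: Enolate O-sulfonylation with N-phenyltriflimide can only give the tetrasubstituted C4=C5 enol triflate, since C4 holds the sole remaining α-hydrogen, the same way 2,2,6-trimethylcyclohexanone is converted into its enol triflate.

Step 8
Reactants: 10 (5R,6S)-5-[(tert-butyldimethylsilyl)oxy]-2,6-dimethyl-6-(prop-2-en-1-yl)cyclohex-1-en-1-yl trifluoromethanesulfonate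
Product: 12 (5R,6S)-5-[(tert-butyldimethylsilyl)oxy]-6-(2-hydroxyethyl)-2,6-dimethylcyclohex-1-en-1-yl trifluoromethanesulfonate, via C8 aldehyde 11 (not isolated)
Conditions: OsO4 (2 mol %), NaIO4, 2,6-lutidine, dioxane/H2O, rt; then NaBH4, MeOH, 0 °C
Reagents that add atoms: sodium periodate (terminal oxygen source, relayed by OsO4), [Na+].[O-]I(=O)(=O)=O
Why: Lemieux–Johnson cleavage attacks only the monosubstituted allyl alkene because the tetrasubstituted, electron-poor enol triflate is inert to OsO4, and borohydride reduction of the crude aldehyde then gives the two-carbon C9–C8 alcohol arm.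

Step 9
Reactants: 12 (5R,6S)-5-[(tert-butyldimethylsilyl)oxy]-6-(2-hydroxyethyl)-2,6-dimethylcyclohex-1-en-1-yl trifluoromethanesulfonate
Product: 13 (4aR,5R)-5-[(tert-butyldimethylsilyl)oxy]-4a,8-dimethyl-3,4,4a,5,6,7-hexahydro-1H-isochromen-1-one (lactone C6(=O)–O–C8–C9 fused at C5/C10; C4=C5 alkene; 1β-OTBS; 10β-CH3)
Conditions: Pd(OAc)2 (5 mol %), PPh3, CO (1 atm), Et3N, DMF, 65 °C
Reagents that add atoms: carbon monoxide, [C-]#[O+]
Why: Palladium-catalysed carbonylative lactonisation (oxidative addition of zerovalent palladium into the C–OTf bond, CO insertion and capture of the acylpalladium by the tethered primary alcohol) attaches C6 to C5 and ties it to O8 in a six-membered unsaturated lactone that locks the conformation of ring A.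

Step 10
Reactants: 13 bicyclic unsaturated lactone
Product: 14 4α,5α-epoxide of lactone 13 (1β-OTBS, 4β-CH3, 10β-CH3; epoxide oxygen on the α face)
Conditions: (CF3CO)2O, urea·H2O2, Na2HPO4, CH2Cl2, 0 °C → rt
Reagents that add atoms: urea–hydrogen peroxide (oxygen donor, as CF3CO3H), NC(N)=O.OO
Why: Prilezhaev epoxidation with peroxytrifluoroacetic acid, a peracid electrophilic enough for a conjugated tetrasubstituted alkene, should take place on the α face because the lactone ring keeps C9 pseudo-equatorial and the angular C14 methyl pseudo-axial over the β face, as in the α-epoxidation of eudesm-4-enes, and this sets the C4 configuration (O α, methyl β).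

Step 11
Reactants: 14 4α,5α-epoxy lactone
Product: 15 trans-fused hydroxy lactone (1β-OTBS, 4α-OH, 4β-CH3, 5α-H, 10β-CH3; lactone C6(=O)–O–C8–C9)
Conditions: SmI2, HMPA, MeOH, THF, −78 → 0 °C
Reagents that add atoms: none
Why: Reductive opening of an α,β-epoxy ester by SmI2 (electron transfer to the lactone carbonyl, cleavage of the C5–O bond to a samarium enolate, protonation) keeps the C4–O bond, and protonation of C5 should be axial from the α face, away from the two β-axial methyls C14 and C15, giving the trans-fused β-hydroxy lactone.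

Step 12
Reactants: 15 trans-fused hydroxy lactone
Product: 16 lactol of 15 (C6 hemiacetal, both anomers; 4α-OH free)
Conditions: iBu2AlH (2.5 equiv), CH2Cl2, −78 °C; aq. potassium sodium tartrate
Reagents that add atoms: none
Why: Partial reduction of a lactone to the lactol by iBu2AlH at low temperature stops at the aluminium hemiacetal, one extra equivalent being consumed by the tertiary hydroxyl, and the anomeric centre formed is of no consequence.

Step 13
Reactants: 16 lactol; 17 2-methylprop-1-enylmagnesium bromide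
Product: 18 ring-A triol: cyclohexane with 1β-OTBS, 10β-CH3, 10α-(2-hydroxyethyl), 4α-OH, 4β-CH3, 5α-H and a (6S)-1-hydroxy-3-methylbut-2-enyl chain on C5
Conditions: 2-methylprop-1-enylmagnesium bromide (5 equiv), THF, −20 → 0 °C; aq. NH4Cl
Reagents that add atoms: 2-methylprop-1-enylmagnesium bromide (compound 17), CC(C)=C[Mg]Br
Why: Grignard addition to the ring-opened hydroxy aldehyde form of the lactol under chelation control, in which the magnesium alkoxide on O4 binds the formyl oxygen in a six-membered chelate and the syn-axial C14 and C15 methyls block the β face of the carbonyl, should deliver the alkenyl group from the α face and give the 6S carbinol.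

Step 14
Reactants: 18 ring-A triol
Product: 19 tris(triethylsilyl) ether of 18 (O4, O6 and O8 as TES ethers; O1 as TBS ether)
Conditions: TESOTf, 2,6-lutidine, CH2Cl2, −78 → 0 °C
Reagents that add atoms: triethylsilyl triflate, CC[Si](CC)(CC)OS(=O)(=O)C(F)(F)F
Why: Exhaustive silylation with the reactive triethylsilyl triflate covers the primary, the allylic secondary and the tertiary hydroxyl in one operation, giving weakly Lewis-basic ethers that tolerate the aluminium reagent of the key step.

Step 15
Reactants: 19 tris(triethylsilyl) ether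
Product: 20 ring-A aldehyde (ene precursor): C8 aldehyde on C9; (6S)-OTES 3-methylbut-2-enyl arm on C5; 1β-OTBS; 4α-OTES
Conditions: (COCl)2, DMSO, CH2Cl2, −78 → −40 °C; Et3N, → 0 °C
Reagents that add atoms: none
Why: Swern oxidation of a primary triethylsilyl ether, in which the chlorosulfonium reagent attacks the unhindered primary Si–O oxygen and the resulting alkoxysulfonium salt collapses to the aldehyde, leaves the hindered secondary and tertiary triethylsilyl ethers and the TBS ether in place.

Step 16
Reactants: 20 ring-A aldehyde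
Product: 21 1β-(tert-butyldimethylsilyloxy)-4α,6α-bis(triethylsilyloxy)eudesm-11(13)-en-8α-ol (trans-decalin, 5α-H, 7α-H, 10β-CH3)
Conditions: Me2AlCl (2 equiv), CH2Cl2, −78 → −40 °C
Reagents that add atoms: none
Why: Me2AlCl binds the C8 aldehyde oxygen, and C7 of the C7=C11 alkene then bonds to C8 while an allylic hydrogen of a C11 methyl passes to oxygen through a six-membered, concerted carbonyl-ene transition state; the aluminium alkoxide formed destroys a methyl–aluminium bond (methane), so no proton is left to ionise the allylic silyl ether. The closest known reaction is the Lewis-acid cyclisation of citronellal to isopulegol. Ring B closes as a six-membered ring in the 6-exo-trig sense at the carbonyl carbon, with the carbonyl oxygen and C11 both left outside the new ring. C7 is controlled by the chair transition state in which the developing propenyl group is equatorial and H6, not the C6 silyloxy group, lies next to the (Z)-methyl of C11 (least allylic strain), and C8 by the aluminium-bound oxygen taking the equatorial position, which together give the trans 7β,8α arrangement. The step needs bond formation at C7 rather than C11 and closure to the trans-decalin only: the first follows from C7 being the less substituted alkene terminus (positive charge develops on tertiary C11), the second from the C9 and C6 arms being trans-diequatorial on ring A, where the syn-axial C14 and C15 methyls force H6 between them and so point C7 towards C9 with O6 equatorial. Either C11 methyl can give up the hydrogen, and both lead to the same 2-propenyl group.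

Step 17
Reactants: 21 8α-alcohol
Product: 22 1β,8α-bis(tert-butyldimethylsilyloxy)-4α,6α-bis(triethylsilyloxy)eudesm-11(13)-ene
Conditions: TBSOTf, 2,6-lutidine, CH2Cl2, −78 → 0 °C
Reagents that add atoms: tert-butyldimethylsilyl triflate, CC(C)(C)[Si](C)(C)OS(=O)(=O)C(F)(F)F
Why: Silylation with a silyl triflate protects the new C8 hydroxyl so that it can neither be acylated in step 19 nor lactonise onto C12 later.

Step 18
Reactants: 22 tetrasilyl ether
Product: 23 1β,8α-bis(tert-butyldimethylsilyloxy)eudesm-11(13)-ene-4α,6α-diol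
Conditions: HF·pyridine, pyridine, THF, 0 °C
Reagents that add atoms: none
Why: Fluoride-mediated desilylation with buffered HF·pyridine distinguishes triethylsilyl from tert-butyldimethylsilyl ethers by their large rate difference, freeing O6 and O4 while O1 and O8 stay protected.

Step 19
Reactants: 23 4α,6α-diol; 24 angelic acid ((Z)-2-methylbut-2-enoic acid)
Product: 26 6α-angeloyloxy-1β,8α-bis(tert-butyldimethylsilyloxy)eudesm-11(13)-en-4α-ol, via angeloyl 2,4,6-trichlorobenzoyl anhydride 25 (not isolated)
Conditions: angelic acid, 2,4,6-trichlorobenzoyl chloride, Et3N, toluene, rt; then 23, toluene, 80 °C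
Reagents that add atoms: angelic acid (compound 24), C/C=C(/C)C(=O)O
Why: Yamaguchi-type esterification through the mixed 2,4,6-trichlorobenzoic anhydride, run without a nucleophilic catalyst so that the Z double bond is not isomerised to the tiglate, acylates the secondary C6 hydroxyl only, the tertiary C4 hydroxyl being too hindered to react.

Step 20
Reactants: 26 6α-angelate
Product: 27 6α-angeloyloxy-1β,8α-bis(tert-butyldimethylsilyloxy)eudesm-11(13)-ene-4α,12-diol
Conditions: SeO2 (0.3 equiv), tBuOOH, CH2Cl2, rt
Reagents that add atoms: tert-butyl hydroperoxide (oxygen source, relayed by SeO2), CC(C)(C)OO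
Why: SeO2 allylic oxidation (ene reaction at the terminal CH2 followed by a 2,3-sigmatropic shift) selects the electron-rich 1,1-disubstituted alkene over the conjugated angelate and the C12 methyl over the hindered C7 methine, giving the 2-substituted allyl alcohol.

Step 21
Reactants: 27 allylic alcohol
Product: 29 6α-angeloyloxy-1β,8α-bis(tert-butyldimethylsilyloxy)-4α-hydroxyeudesm-11(13)-en-12-oic acid, via C12 enal 28 (not isolated)
Conditions: 2,2,6,6-tetramethylpiperidin-1-oxyl (TEMPO, 10 mol %), NaOCl (cat.), NaClO2, MeCN/phosphate buffer (pH 6.7), 35 °C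
Reagents that add atoms: sodium chlorite, [Na+].[O-]Cl=O
Why: Oxoammonium (TEMPO) oxidation of the allylic alcohol to the enal followed in the same flask by chlorite (Pinnick-type) oxidation of the aldehyde gives the acrylic acid without touching the silyl ethers, the tertiary alcohol or the angelate.

Step 22
Reactants: 29 acrylic acid
Product: 30 methyl 6α-angeloyloxy-1β,8α-bis(tert-butyldimethylsilyloxy)-4α-hydroxyeudesm-11(13)-en-12-oate
Conditions: Me3SiCHN2, toluene/MeOH, 0 °C
Reagents that add atoms: trimethylsilyldiazomethane, C[Si](C)(C)C=[N+]=[N-]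
Why: Methyl ester formation with trimethylsilyldiazomethane in methanol is a mild O-methylation of the carboxylic acid that needs neither base nor heat, so neither the angelate geometry nor the acrylate is put at risk.

Step 23
Reactants: 30 bis-TBS methyl ester
Product: 31 methyl 6α-angeloyloxy-1β,4α,8α-trihydroxyeudesm-11(13)-en-12-oate (CNP0136844.1)
Conditions: HF·pyridine, THF, 0 °C → rt
Reagents that add atoms: none
Why: Global fluoride-mediated desilylation with HF·pyridine removes both TBS ethers under weakly acidic conditions that should neither isomerise the angelate nor close a lactone from O8 onto the methyl ester, and gives the target.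

**Compound list**

1 | 2-methylcyclohex-2-en-1-one | CC1=CCCCC1=O | starting material
2 | (S)-2-methylcyclohex-2-en-1-ol | CC1=CCCC[C@@H]1O | intermediate
3 | (1S,2S,6R)-1-methyl-7-oxabicyclo[4.1.0]heptan-2-ol | O[C@H]1CCC[C@H]2O[C@@]12C | intermediate
4 | (1R,6R)-1-methyl-7-oxabicyclo[4.1.0]heptan-2-one | O=C1CCC[C@H]2O[C@@]12C | intermediate
5 | allyl bromide | C=CCBr | starting material
6 | dilithium (3R)-2-methylcyclohex-1-ene-1,3-diolate | [Li+].[Li+].[O-]C1=C(C)[C@H]([O-])CCC1 | intermediate (not isolated)
7 | (2S,3R)-3-hydroxy-2-methyl-2-(prop-2-en-1-yl)cyclohexan-1-one (OH cis to CH3) | O=C1[C@@](C)(CC=C)[C@H](O)CCC1 | intermediate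
8 | (2S,3R)-3-[(tert-butyldimethylsilyl)oxy]-2-methyl-2-(prop-2-en-1-yl)cyclohexan-1-one | O=C1[C@@](C)(CC=C)[C@H](O[Si](C)(C)C(C)(C)C)CCC1 | intermediate
9 | (2S,3R)-3-[(tert-butyldimethylsilyl)oxy]-2,6-dimethyl-2-(prop-2-en-1-yl)cyclohexan-1-one, C6 epimers | O=C1[C@@](C)(CC=C)[C@H](O[Si](C)(C)C(C)(C)C)CCC1C | intermediate
10 | (5R,6S)-5-[(tert-butyldimethylsilyl)oxy]-2,6-dimethyl-6-(prop-2-en-1-yl)cyclohex-1-en-1-yl trifluoromethanesulfonate | CC1=C(OS(=O)(=O)C(F)(F)F)[C@@](C)(CC=C)[C@H](O[Si](C)(C)C(C)(C)C)CC1 | intermediate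
11 | (5R,6S)-5-[(tert-butyldimethylsilyl)oxy]-2,6-dimethyl-6-(2-oxoethyl)cyclohex-1-en-1-yl trifluoromethanesulfonate | CC1=C(OS(=O)(=O)C(F)(F)F)[C@@](C)(CC=O)[C@H](O[Si](C)(C)C(C)(C)C)CC1 | intermediate (not isolated)
12 | (5R,6S)-5-[(tert-butyldimethylsilyl)oxy]-6-(2-hydroxyethyl)-2,6-dimethylcyclohex-1-en-1-yl trifluoromethanesulfonate | CC1=C(OS(=O)(=O)C(F)(F)F)[C@@](C)(CCO)[C@H](O[Si](C)(C)C(C)(C)C)CC1 | intermediate
13 | (4aR,5R)-5-[(tert-butyldimethylsilyl)oxy]-4a,8-dimethyl-3,4,4a,5,6,7-hexahydro-1H-isochromen-1-one | CC1=C2C(=O)OCC[C@@]2(C)[C@H](O[Si](C)(C)C(C)(C)C)CC1 | intermediate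
14 | 4α,5α-epoxide of lactone 13 | C[C@@]12CC[C@@H](O[Si](C)(C)C(C)(C)C)[C@]3(C)CCOC(=O)[C@@]13O2 | intermediate
15 | trans-fused 4α-hydroxy lactone (1β-OTBS, 4β-CH3, 5α-H, 10β-CH3) | O=C1OCC[C@@]2(C)[C@H](O[Si](C)(C)C(C)(C)C)CC[C@@](C)(O)[C@H]12 | intermediate
16 | lactol of 15 (C6 anomers) | OC1OCC[C@@]2(C)[C@H](O[Si](C)(C)C(C)(C)C)CC[C@@](C)(O)[C@H]12 | intermediate
17 | 2-methylprop-1-enylmagnesium bromide | CC(C)=C[Mg]Br | starting material
18 | ring-A triol (6S carbinol, 4α-OH, C8 primary OH, 1β-OTBS) | CC(C)=C[C@H](O)[C@@H]1[C@@](C)(CCO)[C@H](O[Si](C)(C)C(C)(C)C)CC[C@@]1(C)O | intermediate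
19 | tris(triethylsilyl) ether of 18 | CC(C)=C[C@H](O[Si](CC)(CC)CC)[C@@H]1[C@@](C)(CCO[Si](CC)(CC)CC)[C@H](O[Si](C)(C)C(C)(C)C)CC[C@@]1(C)O[Si](CC)(CC)CC | intermediate
20 | ring-A aldehyde with (6S)-OTES 3-methylbut-2-enyl arm (ene precursor) | CC(C)=C[C@H](O[Si](CC)(CC)CC)[C@@H]1[C@@](C)(CC=O)[C@H](O[Si](C)(C)C(C)(C)C)CC[C@@]1(C)O[Si](CC)(CC)CC | intermediate
21 | 1β-(tert-butyldimethylsilyloxy)-4α,6α-bis(triethylsilyloxy)eudesm-11(13)-en-8α-ol | C=C(C)[C@H]1[C@H](O[Si](CC)(CC)CC)[C@@H]2[C@@](C)(C[C@@H]1O)[C@H](O[Si](C)(C)C(C)(C)C)CC[C@@]2(C)O[Si](CC)(CC)CC | intermediate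
22 | 1β,8α-bis(tert-butyldimethylsilyloxy)-4α,6α-bis(triethylsilyloxy)eudesm-11(13)-ene | C=C(C)[C@H]1[C@H](O[Si](CC)(CC)CC)[C@@H]2[C@@](C)(C[C@@H]1O[Si](C)(C)C(C)(C)C)[C@H](O[Si](C)(C)C(C)(C)C)CC[C@@]2(C)O[Si](CC)(CC)CC | intermediate
23 | 1β,8α-bis(tert-butyldimethylsilyloxy)eudesm-11(13)-ene-4α,6α-diol | C=C(C)[C@H]1[C@H](O)[C@@H]2[C@@](C)(C[C@@H]1O[Si](C)(C)C(C)(C)C)[C@H](O[Si](C)(C)C(C)(C)C)CC[C@@]2(C)O | intermediate
24 | angelic acid, (Z)-2-methylbut-2-enoic acid | C/C=C(/C)C(=O)O | starting material
25 | angeloyl 2,4,6-trichlorobenzoyl anhydride | C/C=C(/C)C(=O)OC(=O)c1c(Cl)cc(Cl)cc1Cl | intermediate (not isolated)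
26 | 6α-angeloyloxy-1β,8α-bis(tert-butyldimethylsilyloxy)eudesm-11(13)-en-4α-ol | C=C(C)[C@H]1[C@H](OC(=O)/C(C)=C\C)[C@@H]2[C@@](C)(C[C@@H]1O[Si](C)(C)C(C)(C)C)[C@H](O[Si](C)(C)C(C)(C)C)CC[C@@]2(C)O | intermediate
27 | 6α-angeloyloxy-1β,8α-bis(tert-butyldimethylsilyloxy)eudesm-11(13)-ene-4α,12-diol | C=C(CO)[C@H]1[C@H](OC(=O)/C(C)=C\C)[C@@H]2[C@@](C)(C[C@@H]1O[Si](C)(C)C(C)(C)C)[C@H](O[Si](C)(C)C(C)(C)C)CC[C@@]2(C)O | intermediate
28 | 6α-angeloyloxy-1β,8α-bis(tert-butyldimethylsilyloxy)-4α-hydroxyeudesm-11(13)-en-12-al | C=C(C=O)[C@H]1[C@H](OC(=O)/C(C)=C\C)[C@@H]2[C@@](C)(C[C@@H]1O[Si](C)(C)C(C)(C)C)[C@H](O[Si](C)(C)C(C)(C)C)CC[C@@]2(C)O | intermediate (not isolated)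
29 | 6α-angeloyloxy-1β,8α-bis(tert-butyldimethylsilyloxy)-4α-hydroxyeudesm-11(13)-en-12-oic acid | C=C(C(=O)O)[C@H]1[C@H](OC(=O)/C(C)=C\C)[C@@H]2[C@@](C)(C[C@@H]1O[Si](C)(C)C(C)(C)C)[C@H](O[Si](C)(C)C(C)(C)C)CC[C@@]2(C)O | intermediate
30 | methyl 6α-angeloyloxy-1β,8α-bis(tert-butyldimethylsilyloxy)-4α-hydroxyeudesm-11(13)-en-12-oate | C=C(C(=O)OC)[C@H]1[C@H](OC(=O)/C(C)=C\C)[C@@H]2[C@@](C)(C[C@@H]1O[Si](C)(C)C(C)(C)C)[C@H](O[Si](C)(C)C(C)(C)C)CC[C@@]2(C)O | intermediate
31 | methyl 6α-angeloyloxy-1β,4α,8α-trihydroxyeudesm-11(13)-en-12-oate (CNP0136844.1) | C=C(C(=O)OC)[C@H]1[C@H](OC(=O)/C(C)=C\C)[C@@H]2[C@@](C)(C[C@@H]1O)[C@H](O)CC[C@@]2(C)O | target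

**Totals and risks**

Total step count: 23. Longest linear sequence: 23 steps (1 → 31); compounds 5, 17 and 24 enter as single commercial building blocks.

Steps most likely to fail:

Step 13. The magnesium chelate between O4 and the formyl oxygen may not dominate, so that the Grignard reagent adds to the other rotamer of the aldehyde and facial selectivity at C6 is poor; the open β-hydroxy aldehyde may also fragment by retro-aldol cleavage. The fallback sets C6 by reagent-controlled ketone reduction instead of chelate-controlled addition. It sets out from hydroxy lactone 15: silylation of O4 with TESOTf gives the 4-O-triethylsilyl lactone F1. Addition of 2-methylprop-1-enyllithium at −78 °C, with the released primary alkoxide trapped by TESCl, gives the C6 enone F2. Corey–Bakshi–Shibata reduction with catecholborane, with the oxazaborolidine enantiomer chosen to deliver hydride to the face that gives the 6S configuration, leads to the 6S allylic alcohol F3. Silylation of F3 with TESOTf comes back to the route at 19.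

Step 16. The Lewis acid may ionise the allylic C6 silyl ether or divert the aldehyde into a stepwise Prins pathway with chloride capture, and the alkene, deactivated by the allylic oxygen, may react too slowly. The fallback forms the same C7–C8 bond by intramolecular allylmetal addition. It sets out from tris(triethylsilyl) ether 19: SeO2/tBuOOH oxidises the (E)-methyl of the isopropylidene group to the (E)-allylic alcohol F4. MsCl/Et3N followed by LiCl gives the allylic chloride F5. Swern oxidation of the primary triethylsilyl ether gives the chloro aldehyde F6. CrCl2 (divalent chromium) in THF then generates the allylchromium species, which adds through C7 to the C8 aldehyde in a closed chair transition state (intramolecular Nozaki–Hiyama allylation, anti-selective) and comes back to the route at 21.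

Step 4. The dilithium enolate alkoxide may be quenched by proton transfer, O-allylated, or lose its trans selectivity, and the product alkoxide may undergo retro-aldol ring opening before the quench. The fallback separates epoxide opening from C–C bond formation. It sets out from epoxy ketone 4: SmI2 in THF/MeOH at −90 °C opens the epoxide to (3R)-3-hydroxy-2-methylcyclohexan-1-one F7 (C2 epimers). TBSCl/imidazole gives the silyl ether F8. Me3SiCl/NaI/Et3N in MeCN gives the more substituted trimethylsilyl enol ether F9. Palladium-catalysed allylation of F9 with allyl methyl carbonate under neutral conditions (tris(dibenzylideneacetone)dipalladium Pd2(dba)3, 1,2-bis(diphenylphosphino)ethane, THF; Tsuji–Trost type) then installs the allyl group anti to the silyloxy group and comes back to the route at 8.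

**Further compounds**

F1 | step 13 | 4-O-triethylsilyl ether of hydroxy lactone 15 | O=C1OCC[C@@]2(C)[C@H](O[Si](C)(C)C(C)(C)C)CC[C@@](C)(O[Si](CC)(CC)CC)[C@H]12
F2 | step 13 | C6 enone: ring A with 3-methylbut-2-enoyl group on C5, 4α-OTES, C8-OTES, 1β-OTBS | CC(C)=CC(=O)[C@@H]1[C@@](C)(CCO[Si](CC)(CC)CC)[C@H](O[Si](C)(C)C(C)(C)C)CC[C@@]1(C)O[Si](CC)(CC)CC
F3 | step 13 | 6S allylic alcohol with 4α-OTES, C8-OTES, 1β-OTBS | CC(C)=C[C@H](O)[C@@H]1[C@@](C)(CCO[Si](CC)(CC)CC)[C@H](O[Si](C)(C)C(C)(C)C)CC[C@@]1(C)O[Si](CC)(CC)CC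
F4 | step 16 | (E)-allylic alcohol from oxidation of the (E)-methyl of 19 | OC/C(C)=C/[C@H](O[Si](CC)(CC)CC)[C@@H]1[C@@](C)(CCO[Si](CC)(CC)CC)[C@H](O[Si](C)(C)C(C)(C)C)CC[C@@]1(C)O[Si](CC)(CC)CC
F5 | step 16 | (E)-allylic chloride | ClC/C(C)=C/[C@H](O[Si](CC)(CC)CC)[C@@H]1[C@@](C)(CCO[Si](CC)(CC)CC)[C@H](O[Si](C)(C)C(C)(C)C)CC[C@@]1(C)O[Si](CC)(CC)CC
F6 | step 16 | (E)-allylic chloride with C8 aldehyde | ClC/C(C)=C/[C@H](O[Si](CC)(CC)CC)[C@@H]1[C@@](C)(CC=O)[C@H](O[Si](C)(C)C(C)(C)C)CC[C@@]1(C)O[Si](CC)(CC)CC
F7 | step 4 | (3R)-3-hydroxy-2-methylcyclohexan-1-one, C2 epimers | O=C1C(C)[C@H](O)CCC1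
F8 | step 4 | (3R)-3-[(tert-butyldimethylsilyl)oxy]-2-methylcyclohexan-1-one, C2 epimers | O=C1C(C)[C@H](O[Si](C)(C)C(C)(C)C)CCC1
F9 | step 4 | (3R)-3-[(tert-butyldimethylsilyl)oxy]-2-methyl-1-(trimethylsilyloxy)cyclohex-1-ene | C[Si](C)(C)OC1=C(C)[C@H](O[Si](C)(C)C(C)(C)C)CCC1
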